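Numbering used throughout: ring C1 (O-angelate), C2 (CH2), C3 (CHMe), C4 (CHOH), C5 (CH2), C6 (CH); side chain C7 (CHMe), C8 (CH2), C9 (CHOAc), C10=C11Me2.
Cuts, in order: the two acyl–O bonds. Then C9–C10 (alkenyllithium on a δ-lactone that ties O1 to C9). Then C1–C2 and C3–C4 together (retro-Diels–Alder, after adding a C5=C6 double bond and raising the C3 methyl to CHO). Last, C5=C6 (aldol condensation).
Enabling feature: the cyclohexane holds oxygen at C1 and C4 in a cis-1,4 relation, with the C3 methyl cis to both. This is the imprint of an endo addition of CH2=CH–X to an (E,E)-1,4-dioxygenated diene C1=C6–C5=C4, and acrolein serves as the propene surrogate.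
Forward: a six-carbon chiral-pool block (C1, C6, C7 and its methyl, C8, C9) plus silyloxyacetaldehyde (C5, C4) gives an enal, then a 1-acetoxy-4-silyloxydiene. Acrolein (C2, C3, methyl carbon) closes the only ring. C5=C6 is hydrogenated, CHO is taken down to CH3, the temporary O1–C9 lactone is made and opened by the C4 unit, then angelate, acetate and desilylation follow.
Stereochemistry: C7 comes from monomethyl (R)-3-methylglutarate. C1, C3 and C4 come from the Diels–Alder step (E,E geometry, endo rule, chiral imidazolidinone for the absolute sense). C6 comes from hydroxyl-directed hydrogenation, C9 from CBS reduction, and the Z geometry of the angelate from angelic acid.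

Key step: step 5

Remark: 5 and 6 are mixtures at C5 and C6 (both carbons become sp2 in 7), and lactol 16 is an anomeric mixture. These centres are therefore left open in the SMILES.

Step 1
Reactants: 1 (3R)-5-methoxy-3-methyl-5-oxopentanoic acid (monomethyl (R)-3-methylglutarate)
Product: 2 1-tert-butyl 5-methyl (3S)-3-methylpentanedioate
Conditions: isobutene, cat. H2SO4, CH2Cl2, 0 °C to rt
Reagents that add atoms: isobutene, C=C(C)C
Why: Acid-catalysed tert-butyl esterification (capture of the tert-butyl cation by the free acid) tells the two ends of the glutarate apart, the methyl ester end becoming C1 and the bulky ester end C9, while C7 is untouched (the R to S change is only a change of CIP ranking).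

Step 2
Reactants: 2 1-tert-butyl 5-methyl (3S)-3-methylpentanedioate
Product: 3 tert-butyl (3S)-3-methyl-5-oxopentanoate
Conditions: i-Bu2AlH (1.05 equiv), toluene, −78 °C; aq. potassium sodium tartrate
Reagents that add atoms: none
Why: Partial ester reduction with i-Bu2AlH stops at the tetrahedral aluminium hemiacetal at −78 °C and takes the unhindered methyl ester in preference to the tert-butyl ester, a well-used selectivity.

Step 3
Reactants: 3 tert-butyl (3S)-3-methyl-5-oxopentanoate; 4 (tert-butyldimethylsilyloxy)acetaldehyde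
Product: 7 tert-butyl (3R,4E)-6-[(tert-butyldimethylsilyl)oxy]-4-formyl-3-methylhex-4-enoate, via aldol adduct 5 (not isolated), via acetoxy aldehyde 6 (not isolated)
Conditions: L-proline (20 mol %), DMF, 4 °C, slow addition of 3 to 4 (2 equiv); then Ac2O, Et3N, DMAP (cat.), 0 °C to rt
Reagents that add atoms: acetic anhydride, CC(=O)OC(C)=O (its acetyl group is held only in 6)
Why: Enamine-catalysed direct cross-aldol addition, with the α-unbranched alkyl aldehyde 3 as donor and the more electrophilic α-silyloxy aldehyde 4 as acceptor, is followed in the same flask by acetylation and E1cB loss of acetic acid (aldol condensation), which erases both new centres and gives the more stable (E)-enal.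

Step 4
Reactants: 7 tert-butyl (3R,4E)-6-[(tert-butyldimethylsilyl)oxy]-4-formyl-3-methylhex-4-enoate
Product: 9 tert-butyl (3R,5E)-4-[(E)-(acetyloxy)methylidene]-6-[(tert-butyldimethylsilyl)oxy]-3-methylhex-5-enoate, via potassium dienolate 8 (not isolated)
Conditions: KOt-Bu, THF, −78 °C; then AcCl, −78 °C
Reagents that add atoms: acetyl chloride, CC(=O)Cl; potassium tert-butoxide, CC(C)(C)[O-].[K+] (potassium is held only in 8)
Why: Kinetic γ-deprotonation of the s-trans enal gives the extended potassium dienolate, which the hard acyl chloride traps on oxygen (dienol ester formation), so that O1 ends trans to C5, the C4 silyloxy group ends trans to C6 because allylic 1,3-strain with the C7 branch keeps hydrogen in the inner position, and tert-butoxide cannot harm a tert-butyl ester.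

Step 5
Reactants: 9 tert-butyl (3R,5E)-4-[(E)-(acetyloxy)methylidene]-6-[(tert-butyldimethylsilyl)oxy]-3-methylhex-5-enoate; 10 acrolein
Product: 12 tert-butyl (3R)-3-[(3R,4R,6R)-6-(acetyloxy)-3-[(tert-butyldimethylsilyl)oxy]-4-(hydroxymethyl)cyclohex-1-en-1-yl]butanoate, via cycloadduct aldehyde 11 (not isolated)
Conditions: 10 (3 equiv), (5R)-5-benzyl-2,2,3-trimethylimidazolidin-4-one·HCl (20 mol %), MeCN–H2O 95:5, −10 °C; then EtOH, NaBH4, 0 °C
Reagents that add atoms: none
Why: The amine salt condenses with acrolein to an (E)-iminium ion of lowered LUMO, which adds across s-cis 9 in a concerted, asynchronous [4+2] cycloaddition (C1–C2 bond ahead of C3–C4), water then frees 11 and the catalyst, and NaBH4 reduces 11 in the same flask before loss of silanol or epimerisation at C3 can start. The closest known reaction type is the imidazolidinone-catalysed Diels–Alder reaction of acrolein with 1-acyloxybutadienes. The one ring that closes, the carbocycle C1–C6, is formed by intermolecular suprafacial–suprafacial union of the four-carbon unit C1=C6–C5=C4 and the two-carbon unit C2=C3, so the only geometric demand is the s-cis diene. C1 and C4 become cis because both oxygens hold the outer (E) positions of the diene, C3 becomes cis to them because the iminium carbon lies endo under the diene, and the absolute sense comes from the benzyl group of the (5R)-catalyst, which covers one face of the iminium ion so that the diene bonds to the open face of C3, whereas C7 on its freely rotating bond (CH3 against CH2 flanks) has little say. The step needs C2 on C1 and C3 on C4: the silyloxy group on C4 is a far better donor than the acetoxy group on C1 and, together with the alkyl branch on C6, places the largest HOMO coefficient on C1, which meets the electrophilic CH2 terminus. Isomers of 9 that hold a (Z)-enol unit cannot reach the s-cis form and stay behind, and the tert-butyl ester and the enol acetate tolerate the weakly acidic aqueous medium.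

Step 6
Reactants: 12 tert-butyl (3R)-3-[(3R,4R,6R)-6-(acetyloxy)-3-[(tert-butyldimethylsilyl)oxy]-4-(hydroxymethyl)cyclohex-1-en-1-yl]butanoate
Product: 13 tert-butyl (3R)-3-[(1S,2R,4R,5R)-2-(acetyloxy)-5-[(tert-butyldimethylsilyl)oxy]-4-(hydroxymethyl)cyclohexyl]butanoate
Conditions: H2 (1 atm), [Ir(cod)(PCy3)(py)]PF6 (5 mol %), CH2Cl2, rt
Reagents that add atoms: none
Why: In this hydroxyl-directed homogeneous hydrogenation the cationic iridium catalyst binds the CH2OH group (helped by the acetate carbonyl), which lies on the same ring face as O1 and O4, and delivers H2 to that face, so H6 becomes cis to O1 and the side chain trans to it (the configuration needed at C6).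

Step 7
Reactants: 13 tert-butyl (3R)-3-[(1S,2R,4R,5R)-2-(acetyloxy)-5-[(tert-butyldimethylsilyl)oxy]-4-(hydroxymethyl)cyclohexyl]butanoate
Product: 14 tert-butyl (3R)-3-[(1S,2R,4R,5R)-2-(acetyloxy)-5-[(tert-butyldimethylsilyl)oxy]-4-[(tosyloxy)methyl]cyclohexyl]butanoate
Conditions: TsCl, pyridine, DMAP (cat.), CH2Cl2, 0 °C to rt
Reagents that add atoms: 4-toluenesulfonyl chloride, Cc1ccc(cc1)S(=O)(=O)Cl
Why: Standard sulfonylation of the only free (primary) hydroxyl group turns the helper oxygen into a leaving group.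

Step 8
Reactants: 14 tert-butyl (3R)-3-[(1S,2R,4R,5R)-2-(acetyloxy)-5-[(tert-butyldimethylsilyl)oxy]-4-[(tosyloxy)methyl]cyclohexyl]butanoate
Product: 15 (3R)-3-[(1S,2R,4S,5R)-5-[(tert-butyldimethylsilyl)oxy]-2-hydroxy-4-methylcyclohexyl]butan-1-ol
Conditions: LiEt3BH (excess), THF, 0 to 50 °C; aq. work-up
Reagents that add atoms: none
Why: LiEt3BH is the hydride of choice for SN2 displacement of hindered primary tosylates (C–O to C–H, giving the C3 methyl group without touching C3) and in the same operation cleaves the acetate and reduces the tert-butyl ester, while in the chair of 14 O1 and CH2OTs are both equatorial, so bridged ether formation should not compete.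

Step 9
Reactants: 15 (3R)-3-[(1S,2R,4S,5R)-5-[(tert-butyldimethylsilyl)oxy]-2-hydroxy-4-methylcyclohexyl]butan-1-ol
Product: 17 (4R,4aS,6R,7S,8aR)-6-[(tert-butyldimethylsilyl)oxy]-4,7-dimethyloctahydro-2H-chromen-2-one, via lactol 16 (not isolated)
Conditions: TEMPO (10 mol %), PhI(OAc)2 (2.5 equiv), CH2Cl2, rt
Reagents that add atoms: none
Why: Oxoammonium oxidation picks the primary alcohol, the aldehyde closes onto O1 to the six-membered lactol, and this is oxidised on to the trans-fused δ-lactone (oxidative lactonisation of a 1,5-diol), a temporary ring that masks O1 and activates C9 at once.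

Step 10
Reactants: 17 (4R,4aS,6R,7S,8aR)-6-[(tert-butyldimethylsilyl)oxy]-4,7-dimethyloctahydro-2H-chromen-2-one; 18 1-bromo-2-methylprop-1-ene
Product: 19 (6R)-6-[(1S,2R,4S,5R)-5-[(tert-butyldimethylsilyl)oxy]-2-hydroxy-4-methylcyclohexyl]-2-methylhept-2-en-4-one
Conditions: 18, t-BuLi (2 equiv), Et2O, −78 °C; then 17, THF, −78 °C; aq. NH4Cl at −78 °C
Reagents that add atoms: none
Why: Addition of an alkenyllithium to a δ-lactone at −78 °C stops at the lithium lactolate, which opens to the δ-hydroxy enone only on quenching, so C9–C10 is made and O1 is set free as the only hydroxyl group.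

Step 11
Reactants: 19 (6R)-6-[(1S,2R,4S,5R)-5-[(tert-butyldimethylsilyl)oxy]-2-hydroxy-4-methylcyclohexyl]-2-methylhept-2-en-4-one; 20 angelic acid ((2Z)-2-methylbut-2-enoic acid)
Product: 21 (1R,2S,4R,5S)-4-[(tert-butyldimethylsilyl)oxy]-5-methyl-2-[(2R)-6-methyl-4-oxohept-5-en-2-yl]cyclohexyl (2Z)-2-methylbut-2-enoate
Conditions: 20, 2,4,6-trichlorobenzoyl chloride, Et3N, toluene, rt; then 19, 80 °C
Reagents that add atoms: none
Why: Yamaguchi-type mixed-anhydride esterification without a nucleophilic catalyst is the established way to acylate hindered secondary alcohols with angelic acid without Z to E drift to the tiglate.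

Step 12
Reactants: 21 (1R,2S,4R,5S)-4-[(tert-butyldimethylsilyl)oxy]-5-methyl-2-[(2R)-6-methyl-4-oxohept-5-en-2-yl]cyclohexyl (2Z)-2-methylbut-2-enoate
Product: 22 (1R,2S,4R,5S)-4-[(tert-butyldimethylsilyl)oxy]-2-[(2R,4R)-4-hydroxy-6-methylhept-5-en-2-yl]-5-methylcyclohexyl (2Z)-2-methylbut-2-enoate
Conditions: (S)-2-methyl-CBS-oxazaborolidine (20 mol %), catecholborane, toluene, −78 °C
Reagents that add atoms: none
Why: In this Corey–Bakshi–Shibata reduction the ketone binds the (S)-oxazaborolidine with the isobutenyl group as the large and C8H2 as the small substituent, so hydride reaches the face that gives (9R), and catecholborane at −78 °C leaves the angelate and the alkenes alone.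

Step 13
Reactants: 22 (1R,2S,4R,5S)-4-[(tert-butyldimethylsilyl)oxy]-2-[(2R,4R)-4-hydroxy-6-methylhept-5-en-2-yl]-5-methylcyclohexyl (2Z)-2-methylbut-2-enoate
Product: 23 (1R,2S,4R,5S)-2-[(2R,4R)-4-(acetyloxy)-6-methylhept-5-en-2-yl]-4-[(tert-butyldimethylsilyl)oxy]-5-methylcyclohexyl (2Z)-2-methylbut-2-enoate
Conditions: Ac2O, pyridine, DMAP (cat.), CH2Cl2, 0 °C
Reagents that add atoms: acetic anhydride, CC(=O)OC(C)=O
Why: Routine DMAP-catalysed acetylation of the only free hydroxyl group proceeds with retention at C9.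

Step 14
Reactants: 23 (1R,2S,4R,5S)-2-[(2R,4R)-4-(acetyloxy)-6-methylhept-5-en-2-yl]-4-[(tert-butyldimethylsilyl)oxy]-5-methylcyclohexyl (2Z)-2-methylbut-2-enoate
Product: 24 (1R,2S,4R,5S)-2-[(2R,4R)-4-(acetyloxy)-6-methylhept-5-en-2-yl]-4-hydroxy-5-methylcyclohexyl (2Z)-2-methylbut-2-enoate (target)
Conditions: HF·pyridine, pyridine, THF, 0 °C to rt
Reagents that add atoms: none
Why: Fluoride-driven Si–O cleavage in a buffered, weakly acidic medium frees the axial C4 hydroxyl group without ester migration, hydrolysis or ionisation of the allylic acetate.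

Compound list
1 | (3R)-5-methoxy-3-methyl-5-oxopentanoic acid | COC(=O)C[C@H](C)CC(=O)O | starting material
2 | 1-tert-butyl 5-methyl (3S)-3-methylpentanedioate | COC(=O)C[C@H](C)CC(=O)OC(C)(C)C | intermediate
3 | tert-butyl (3S)-3-methyl-5-oxopentanoate | O=CC[C@H](C)CC(=O)OC(C)(C)C | intermediate
4 | (tert-butyldimethylsilyloxy)acetaldehyde | O=CCO[Si](C)(C)C(C)(C)C | starting material
5 | tert-butyl (3R)-6-[(tert-butyldimethylsilyl)oxy]-4-formyl-5-hydroxy-3-methylhexanoate (mixture at C4 and C5 of the hexanoate) | O=CC(C(O)CO[Si](C)(C)C(C)(C)C)[C@H](C)CC(=O)OC(C)(C)C | intermediate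
6 | tert-butyl (3R)-5-(acetyloxy)-6-[(tert-butyldimethylsilyl)oxy]-4-formyl-3-methylhexanoate (mixture at C4 and C5 of the hexanoate) | O=CC(C(OC(C)=O)CO[Si](C)(C)C(C)(C)C)[C@H](C)CC(=O)OC(C)(C)C | intermediate
7 | tert-butyl (3R,4E)-6-[(tert-butyldimethylsilyl)oxy]-4-formyl-3-methylhex-4-enoate | O=C/C(=C/CO[Si](C)(C)C(C)(C)C)[C@H](C)CC(=O)OC(C)(C)C | intermediate
8 | potassium (1E,3E)-dienolate of 7 | [K+].[O-]/C=C(/C=C/O[Si](C)(C)C(C)(C)C)[C@H](C)CC(=O)OC(C)(C)C | intermediate
9 | tert-butyl (3R,5E)-4-[(E)-(acetyloxy)methylidene]-6-[(tert-butyldimethylsilyl)oxy]-3-methylhex-5-enoate | CC(=O)O/C=C(/C=C/O[Si](C)(C)C(C)(C)C)[C@H](C)CC(=O)OC(C)(C)C | intermediate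
10 | acrolein | C=CC=O | starting material
11 | tert-butyl (3R)-3-[(3R,4S,6R)-6-(acetyloxy)-3-[(tert-butyldimethylsilyl)oxy]-4-formylcyclohex-1-en-1-yl]butanoate | CC(=O)O[C@@H]1C[C@H](C=O)[C@H](O[Si](C)(C)C(C)(C)C)C=C1[C@H](C)CC(=O)OC(C)(C)C | intermediate
12 | tert-butyl (3R)-3-[(3R,4R,6R)-6-(acetyloxy)-3-[(tert-butyldimethylsilyl)oxy]-4-(hydroxymethyl)cyclohex-1-en-1-yl]butanoate | CC(=O)O[C@@H]1C[C@H](CO)[C@H](O[Si](C)(C)C(C)(C)C)C=C1[C@H](C)CC(=O)OC(C)(C)C | intermediate
13 | tert-butyl (3R)-3-[(1S,2R,4R,5R)-2-(acetyloxy)-5-[(tert-butyldimethylsilyl)oxy]-4-(hydroxymethyl)cyclohexyl]butanoate | CC(=O)O[C@@H]1C[C@H](CO)[C@H](O[Si](C)(C)C(C)(C)C)C[C@H]1[C@H](C)CC(=O)OC(C)(C)C | intermediate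
14 | tert-butyl (3R)-3-[(1S,2R,4R,5R)-2-(acetyloxy)-5-[(tert-butyldimethylsilyl)oxy]-4-[(tosyloxy)methyl]cyclohexyl]butanoate | CC(=O)O[C@@H]1C[C@H](COS(=O)(=O)c2ccc(C)cc2)[C@H](O[Si](C)(C)C(C)(C)C)C[C@H]1[C@H](C)CC(=O)OC(C)(C)C | intermediate
15 | (3R)-3-[(1S,2R,4S,5R)-5-[(tert-butyldimethylsilyl)oxy]-2-hydroxy-4-methylcyclohexyl]butan-1-ol | O[C@@H]1C[C@H](C)[C@H](O[Si](C)(C)C(C)(C)C)C[C@H]1[C@H](C)CCO | intermediate
16 | (4R,4aS,6R,7S,8aR)-6-[(tert-butyldimethylsilyl)oxy]-4,7-dimethyloctahydro-2H-chromen-2-ol (anomeric mixture) | O1[C@@H]2C[C@H](C)[C@H](O[Si](C)(C)C(C)(C)C)C[C@H]2[C@H](C)CC1O | intermediate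
17 | (4R,4aS,6R,7S,8aR)-6-[(tert-butyldimethylsilyl)oxy]-4,7-dimethyloctahydro-2H-chromen-2-one | O1[C@@H]2C[C@H](C)[C@H](O[Si](C)(C)C(C)(C)C)C[C@H]2[C@H](C)CC1=O | intermediate
18 | 1-bromo-2-methylprop-1-ene | CC(C)=CBr | starting material
19 | (6R)-6-[(1S,2R,4S,5R)-5-[(tert-butyldimethylsilyl)oxy]-2-hydroxy-4-methylcyclohexyl]-2-methylhept-2-en-4-one | O[C@@H]1C[C@H](C)[C@H](O[Si](C)(C)C(C)(C)C)C[C@H]1[C@H](C)CC(=O)C=C(C)C | intermediate
20 | angelic acid, (2Z)-2-methylbut-2-enoic acid | C/C=C(/C)C(=O)O | starting material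
21 | (1R,2S,4R,5S)-4-[(tert-butyldimethylsilyl)oxy]-5-methyl-2-[(2R)-6-methyl-4-oxohept-5-en-2-yl]cyclohexyl (2Z)-2-methylbut-2-enoate | C/C=C(/C)C(=O)O[C@@H]1C[C@H](C)[C@H](O[Si](C)(C)C(C)(C)C)C[C@H]1[C@H](C)CC(=O)C=C(C)C | intermediate
22 | (1R,2S,4R,5S)-4-[(tert-butyldimethylsilyl)oxy]-2-[(2R,4R)-4-hydroxy-6-methylhept-5-en-2-yl]-5-methylcyclohexyl (2Z)-2-methylbut-2-enoate | C/C=C(/C)C(=O)O[C@@H]1C[C@H](C)[C@H](O[Si](C)(C)C(C)(C)C)C[C@H]1[C@H](C)C[C@H](C=C(C)C)O | intermediate
23 | (1R,2S,4R,5S)-2-[(2R,4R)-4-(acetyloxy)-6-methylhept-5-en-2-yl]-4-[(tert-butyldimethylsilyl)oxy]-5-methylcyclohexyl (2Z)-2-methylbut-2-enoate | C/C=C(/C)C(=O)O[C@@H]1C[C@H](C)[C@H](O[Si](C)(C)C(C)(C)C)C[C@H]1[C@H](C)C[C@H](C=C(C)C)OC(C)=O | intermediate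
24 | (1R,2S,4R,5S)-2-[(2R,4R)-4-(acetyloxy)-6-methylhept-5-en-2-yl]-4-hydroxy-5-methylcyclohexyl (2Z)-2-methylbut-2-enoate | C/C=C(/C)C(=O)O[C@@H]1C[C@H](C)[C@H](O)C[C@H]1[C@H](C)C[C@H](C=C(C)C)OC(C)=O | target

Total step count: 14. Longest linear sequence: 14 steps (1 to 24).

Steps most likely to fail
1. Step 5.
- What may go wrong: the silyl dienol ether is hydrolysed by the aqueous acidic medium before cycloaddition. The reaction may also take a stepwise Mukaiyama–Michael course that ends open-chain, or facial control may be weak.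
- Fallback, from 9: switch to anhydrous two-point Lewis-acid catalysis. 3-Acryloyl-1,3-oxazolidin-2-one and [Cu((S,S)-t-Bu-box)](SbF6)2 (divalent copper, square-planar chelate of the imide) in CH2Cl2 should give the endo imide cycloadduct F1.
- Return: reductive cleavage of the imide with LiBH4 and MeOH (1 equiv) in Et2O at 0 °C rejoins the route at 12.

2. Step 4.
- What may go wrong: geometric control at C1=C6 is lost through reaction of the s-cis enal, or acylation takes place on carbon.
- Fallback, from 7: soft enolisation with TMSOTf and Et3N in Et2O goes through the s-trans O-silyl oxocarbenium ion, followed by γ-deprotonation by the amine. This sets the geometry first and gives the trimethylsilyl dienol ether F2.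
- Return: KOt-Bu at −78 °C attacks only the small silyl group and releases 8 with retention of geometry, and AcCl then gives 9.

3. Step 6.
- What may go wrong: poor facial selectivity if the directing group binds weakly, or sluggish reduction of the hindered, doubly oxygen-flanked alkene.
- Fallback, from 12: radical hydrogen-atom-transfer hydrogenation (Mn(dpm)3, PhSiH3, t-BuOOH, i-PrOH, rt). Here H adds to C5, and the tertiary C6 radical takes up the second H under thermodynamic control, which places the side chain equatorial and trans to O1.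
- Return: this leads straight to 13 and makes no new compound (F0).

Further compounds
F1 | step 5 | tert-butyl (3R)-3-[(3R,4S,6R)-6-(acetyloxy)-3-[(tert-butyldimethylsilyl)oxy]-4-(2-oxo-1,3-oxazolidine-3-carbonyl)cyclohex-1-en-1-yl]butanoate | CC(=O)O[C@@H]1C[C@H](C(=O)N2CCOC2=O)[C@H](O[Si](C)(C)C(C)(C)C)C=C1[C@H](C)CC(=O)OC(C)(C)C
F2 | step 4 | tert-butyl (3R,5E)-6-[(tert-butyldimethylsilyl)oxy]-3-methyl-4-[(E)-[(trimethylsilyl)oxy]methylidene]hex-5-enoate | C[Si](C)(C)O/C=C(/C=C/O[Si](C)(C)C(C)(C)C)[C@H](C)CC(=O)OC(C)(C)C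
F0 | step 6 | none | none
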